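**Retrosynthetic overview**
1. The target (30) ⇐ hexabenzyl ether 29 (neutral hydrogenolysis last) ⇐ aldehyde 25 + aryl Grignard, then oxidation; 25 ⇐ all-cis indanylmethanol 24.
2. The all-cis C-1/C-2/C-3 triad ⇐ syn-hydrogenation of 1H-indene 21 on the face away from its only stereocentre, C-1.
3. 21 ⇐ arylcerium addition and dehydration on indanone 16 ⇐ Friedel–Crafts acylation of acid 14 (the only ring made is the cyclopentane, closed onto a bought resorcinol-type ring).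
4. 14 ⇐ auxiliary removal and nitro → CO2H from γ-nitro imide 11 ⇐ key intermolecular Michael addition of the titanium enolate of arylacetyl oxazolidinone 6 to nitrostyrene 9 (sets C-1).
5. 6 and 9 ⇐ methyl 3,5-dihydroxyphenylacetate, (R)-4-benzyloxazolidin-2-one, 4-benzyloxybenzaldehyde, nitromethane.

Assumption: the SMILES is taken literally; it encodes (1R,2R,3R), i.e. the 1-aroyl, 2-aryl and 3-aryl groups all on one face of the indane (all-cis), and that isomer is the target.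

**Route**

Step 1
Reactants: 1 methyl 2-(3,5-dihydroxyphenyl)acetate
Product: 2 methyl 2-[3,5-bis(benzyloxy)phenyl]acetate
Conditions: BnBr (2.3 equiv), K2CO3, acetone, reflux
Reagents that add atoms: benzyl bromide, BrCc1ccccc1
Why: Williamson ether synthesis; the phenoxides are alkylated while the much less acidic ester α-CH2 is untouched.

Step 2
Reactants: 2 methyl 2-[3,5-bis(benzyloxy)phenyl]acetate
Product: 3 2-[3,5-bis(benzyloxy)phenyl]acetic acid
Conditions: LiOH·H2O, THF–MeOH–H2O, rt; then 1 M HCl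
Reagents that add atoms: lithium hydroxide, [Li+].[OH-]
Why: Ester saponification; aryl benzyl ethers are inert to hydroxide.

Step 3
Reactants: 3 2-[3,5-bis(benzyloxy)phenyl]acetic acid; 4 (R)-4-benzyl-1,3-oxazolidin-2-one
Product: 6 (R)-4-benzyl-3-{2-[3,5-bis(benzyloxy)phenyl]acetyl}-1,3-oxazolidin-2-one, via 2-[3,5-bis(benzyloxy)phenyl]acetic pivalic anhydride 5 (not isolated)
Conditions: PivCl, Et3N, THF, −20 °C; then LiCl, 4, −20 °C → rt
Reagents that add atoms: none
Why: Mixed-anhydride N-acylation of the oxazolidinone (LiCl/Et3N variant), with attack at the less hindered arylacetyl carbonyl; no stereocentre is formed.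

Step 4
Reactants: 7 4-(benzyloxy)benzaldehyde; 8 nitromethane
Product: 9 (E)-1-(benzyloxy)-4-(2-nitroethenyl)benzene
Conditions: NH4OAc, AcOH, 100 °C
Reagents that add atoms: none
Why: Henry (nitroaldol) condensation with in situ dehydration gives the conjugated, crystalline E-nitroalkene.

Step 5
Reactants: 6 (R)-4-benzyl-3-{2-[3,5-bis(benzyloxy)phenyl]acetyl}-1,3-oxazolidin-2-one; 9 (E)-1-(benzyloxy)-4-(2-nitroethenyl)benzene
Product: 11 (R)-4-benzyl-3-{(2R)-2-[3,5-bis(benzyloxy)phenyl]-3-[4-(benzyloxy)phenyl]-4-nitrobutanoyl}-1,3-oxazolidin-2-one (C-3 epimers), via trichlorotitanium (Z)-enolate of 6 10 (not isolated)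
Conditions: TiCl4 (1.05 equiv), i-Pr2NEt (1.1 equiv), CH2Cl2, −78 °C; then 9, TiCl4 (1.0 equiv), −78 → −40 °C; aq NH4Cl; chromatography/crystallisation
Reagents that add atoms: none
Why: Evans auxiliary-controlled Michael addition: the nitroalkene attacks the chelated (Z)-titanium enolate on the face opposite the oxazolidinone benzyl group, which fixes the α-centre (the future C-1) as R, while the neighbouring ArCH centre forms as a mixture that is erased in step 11.

Step 6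
Reactants: 11 the Michael adduct
Product: 12 (2R)-2-[3,5-bis(benzyloxy)phenyl]-3-[4-(benzyloxy)phenyl]-4-nitrobutan-1-ol (C-3 epimers)
Conditions: LiBH4 (excess), MeOH (1 equiv), THF, 0 °C; aq NH4Cl (pH 5)
Reagents that add atoms: none
Why: Reductive cleavage of the imide by hydride attack at the exocyclic carbonyl releases the auxiliary and turns the epimerisable α-aryl acyl centre into a configurationally stable CH–CH2OH; an aliphatic nitro group is inert to borohydride.

Step 7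
Reactants: 12 the nitro alcohol
Product: 13 tert-butyl{[(2R)-2-[3,5-bis(benzyloxy)phenyl]-3-[4-(benzyloxy)phenyl]-4-nitrobutyl]oxy}diphenylsilane (C-3 epimers)
Conditions: TBDPSCl, imidazole, CH2Cl2, 0 °C → rt
Reagents that add atoms: tert-butyl(chloro)diphenylsilane, CC(C)(C)[Si](Cl)(c1ccccc1)c1ccccc1
Why: Silylation of the primary alcohol gives a bulky group that survives acid, organometallics and hydrogenation and later shields one face of the indene.

Step 8
Reactants: 13 the silyl ether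
Product: 14 (3R)-3-[3,5-bis(benzyloxy)phenyl]-2-[4-(benzyloxy)phenyl]-4-[(tert-butyldiphenylsilyl)oxy]butanoic acid (C-2 epimers)
Conditions: NaNO2, AcOH, DMSO, 35 °C
Reagents that add atoms: sodium nitrite, [Na+].[O-]N=O
Why: Oxidative Nef-type conversion of a primary nitroalkane into a carboxylic acid via the nitrolic acid; it is mild enough for silyl and benzyl ethers and leaves the C-3 stereocentre untouched.

Step 9
Reactants: 14 the acid
Product: 16 (2S,3R)-5,7-bis(benzyloxy)-2-[4-(benzyloxy)phenyl]-3-{[(tert-butyldiphenylsilyl)oxy]methyl}-2,3-dihydro-1H-inden-1-one (2,3-trans), via mixed trifluoroacetic anhydride 15 (not isolated)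
Conditions: (CF3CO)2O, CH2Cl2, 0 °C → rt; aq NaHCO3 wash; then cat. Et3N, CH2Cl2, rt
Reagents that add atoms: none
Why: Trifluoroacetic anhydride activates the acid as its mixed anhydride, and intramolecular Friedel–Crafts acylation onto the 3,5-dialkoxyphenyl ring (ortho/para to both ethers, the two ortho sites being equivalent) closes the five-membered ring; the centre α to the ketone is then equilibrated to trans by the amine and the CH2OTBDPS-bearing centre is not touched.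

Step 10
Reactants: 16 the indanone; 17 1,3-bis(benzyloxy)-5-bromobenzene
Product: 20 (2S,3R)-5,7-bis(benzyloxy)-1-[3,5-bis(benzyloxy)phenyl]-2-[4-(benzyloxy)phenyl]-3-{[(tert-butyldiphenylsilyl)oxy]methyl}-2,3-dihydro-1H-inden-1-ol (C-1 epimers), via [3,5-bis(benzyloxy)phenyl]lithium 18 (not isolated), via [3,5-bis(benzyloxy)phenyl]cerium dichloride 19 (not isolated)
Conditions: 17, n-BuLi, THF, −78 °C; anhydrous CeCl3, −78 °C; then 16, −78 → −30 °C; aq NH4Cl
Reagents that add atoms: none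
Why: 1,2-Addition of a weakly basic arylcerium reagent to the hindered, enolisable ketone installs the second resorcinol ring; the carbinol configuration is irrelevant.

Step 11
Reactants: 20 the tertiary alcohol
Product: 21 tert-butyl({(1S)-4,6-bis(benzyloxy)-3-[3,5-bis(benzyloxy)phenyl]-2-[4-(benzyloxy)phenyl]-1H-inden-1-yl}methoxy)diphenylsilane
Conditions: TsOH·H2O (5 mol %), 4 Å MS, toluene, rt; aq NaHCO3 wash; used at once
Reagents that add atoms: none
Why: E1 dehydration of the tertiary doubly benzylic alcohol can only lose the C-2 proton, giving the tetrasubstituted indene with C-1 untouched (the descriptor becomes S only because C-2 is now sp2); no base is used because base would racemise C-1 through the indenyl anion.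

Step 12
Reactants: 21 the indene
Product: 22 (1R,2R,3R)-1-{[(tert-butyldiphenylsilyl)oxy]methyl}-3-(3,5-dihydroxyphenyl)-2-(4-hydroxyphenyl)-2,3-dihydro-1H-indene-4,6-diol (all-cis)
Conditions: H2 (5 bar), 10 % Pd/C, EtOAc–MeOH, rt
Reagents that add atoms: none
Why: Heterogeneous syn-hydrogenation adds both hydrogens to the face anti to the C-1 CH2OTBDPS group, which places the C-2 and C-3 aryl groups on the same face as the C-1 substituent (the usual all-cis outcome for 1,2,3-trisubstituted indenes); the five benzyl ethers are hydrogenolysed in the same operation.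

Step 13
Reactants: 22 the pentaphenol
Product: 23 tert-butyl({(1R,2R,3R)-4,6-bis(benzyloxy)-3-[3,5-bis(benzyloxy)phenyl]-2-[4-(benzyloxy)phenyl]-2,3-dihydro-1H-inden-1-yl}methoxy)diphenylsilane
Conditions: BnBr (6 equiv), K2CO3, DMF, rt → 40 °C, N2
Reagents that add atoms: benzyl bromide, BrCc1ccccc1
Why: Williamson etherification of the five phenols puts back a protecting group that can be removed at the end under neutral conditions; the three benzylic C–H stereocentres are not acidic enough for K2CO3.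

Step 14
Reactants: 23 the silyl ether
Product: 24 {(1R,2R,3R)-4,6-bis(benzyloxy)-3-[3,5-bis(benzyloxy)phenyl]-2-[4-(benzyloxy)phenyl]-2,3-dihydro-1H-inden-1-yl}methanol
Conditions: TBAF, THF, rt
Reagents that add atoms: none
Why: Fluoride-mediated desilylation; nothing else in the molecule reacts with TBAF.

Step 15
Reactants: 24 the primary alcohol
Product: 25 (1R,2R,3R)-4,6-bis(benzyloxy)-3-[3,5-bis(benzyloxy)phenyl]-2-[4-(benzyloxy)phenyl]-2,3-dihydro-1H-indene-1-carbaldehyde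
Conditions: Dess–Martin periodinane, NaHCO3, CH2Cl2, 0 °C; used crude at once
Reagents that add atoms: none
Why: Dess–Martin oxidation under buffered, non-basic conditions gives the α-aryl aldehyde without enolisation of C-1.

Step 16
Reactants: 25 the aldehyde; 26 1-(benzyloxy)-4-bromobenzene
Product: 28 {(1R,2R,3R)-4,6-bis(benzyloxy)-3-[3,5-bis(benzyloxy)phenyl]-2-[4-(benzyloxy)phenyl]-2,3-dihydro-1H-inden-1-yl}[4-(benzyloxy)phenyl]methanol (carbinol epimers), via [4-(benzyloxy)phenyl]magnesium bromide 27 (not isolated)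
Conditions: 26, Mg, THF, 40 °C; then 25, THF, −78 °C; aq NH4Cl
Reagents that add atoms: none
Why: Grignard 1,2-addition to the aldehyde at −78 °C outruns enolisation; the new carbinol centre forms as a mixture that the next oxidation removes.

Step 17
Reactants: 28 the carbinol
Product: 29 {(1R,2R,3R)-4,6-bis(benzyloxy)-3-[3,5-bis(benzyloxy)phenyl]-2-[4-(benzyloxy)phenyl]-2,3-dihydro-1H-inden-1-yl}[4-(benzyloxy)phenyl]methanone
Conditions: Dess–Martin periodinane, NaHCO3, CH2Cl2, 0 °C → rt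
Reagents that add atoms: none
Why: Dess–Martin oxidation of the secondary benzylic alcohol to the aryl ketone under buffered neutral conditions leaves the enolisable C-1 centre as set.

Step 18
Reactants: 29 the hexabenzyl ketone
Product: 30 [(1R,2R,3R)-3-(3,5-dihydroxyphenyl)-4,6-dihydroxy-2-(4-hydroxyphenyl)-2,3-dihydro-1H-inden-1-yl](4-hydroxyphenyl)methanone
Conditions: H2 (1 atm), 10 % Pd/C, EtOAc–MeOH, rt
Reagents that add atoms: none
Why: Hydrogenolysis of the six aryl benzyl ethers is neutral, so the contra-thermodynamic C-1 centre α to the ketone is not epimerised, and the aryl ketone is not reduced at 1 atm.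

**Compound list**
1 | methyl 2-(3,5-dihydroxyphenyl)acetate | COC(=O)Cc1cc(O)cc(O)c1 | starting material
2 | methyl 2-[3,5-bis(benzyloxy)phenyl]acetate | COC(=O)Cc1cc(OCc2ccccc2)cc(OCc2ccccc2)c1 | intermediate
3 | 2-[3,5-bis(benzyloxy)phenyl]acetic acid | OC(=O)Cc1cc(OCc2ccccc2)cc(OCc2ccccc2)c1 | intermediate
4 | (R)-4-benzyl-1,3-oxazolidin-2-one | O=C1N[C@H](Cc2ccccc2)CO1 | starting material
5 | 2-[3,5-bis(benzyloxy)phenyl]acetic pivalic anhydride | CC(C)(C)C(=O)OC(=O)Cc1cc(OCc2ccccc2)cc(OCc2ccccc2)c1 | intermediate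
6 | (R)-4-benzyl-3-{2-[3,5-bis(benzyloxy)phenyl]acetyl}-1,3-oxazolidin-2-one | O=C(Cc1cc(OCc2ccccc2)cc(OCc2ccccc2)c1)N1[C@H](Cc2ccccc2)COC1=O | intermediate
7 | 4-(benzyloxy)benzaldehyde | O=Cc1ccc(OCc2ccccc2)cc1 | starting material
8 | nitromethane | C[N+](=O)[O-] | starting material
9 | (E)-1-(benzyloxy)-4-(2-nitroethenyl)benzene | O=[N+]([O-])/C=C/c1ccc(OCc2ccccc2)cc1 | intermediate
10 | trichlorotitanium (Z)-enolate of 6 | Cl[Ti](Cl)(Cl)O/C(=C\c1cc(OCc2ccccc2)cc(OCc2ccccc2)c1)N1[C@H](Cc2ccccc2)COC1=O | intermediate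
11 | (R)-4-benzyl-3-{(2R)-2-[3,5-bis(benzyloxy)phenyl]-3-[4-(benzyloxy)phenyl]-4-nitrobutanoyl}-1,3-oxazolidin-2-one (C-3 epimers) | O=C([C@@H](c1cc(OCc2ccccc2)cc(OCc2ccccc2)c1)C(C[N+](=O)[O-])c1ccc(OCc2ccccc2)cc1)N1[C@H](Cc2ccccc2)COC1=O | intermediate
12 | (2R)-2-[3,5-bis(benzyloxy)phenyl]-3-[4-(benzyloxy)phenyl]-4-nitrobutan-1-ol (C-3 epimers) | OC[C@@H](c1cc(OCc2ccccc2)cc(OCc2ccccc2)c1)C(C[N+](=O)[O-])c1ccc(OCc2ccccc2)cc1 | intermediate
13 | tert-butyl{[(2R)-2-[3,5-bis(benzyloxy)phenyl]-3-[4-(benzyloxy)phenyl]-4-nitrobutyl]oxy}diphenylsilane (C-3 epimers) | CC(C)(C)[Si](c1ccccc1)(c1ccccc1)OC[C@@H](c1cc(OCc2ccccc2)cc(OCc2ccccc2)c1)C(C[N+](=O)[O-])c1ccc(OCc2ccccc2)cc1 | intermediate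
14 | (3R)-3-[3,5-bis(benzyloxy)phenyl]-2-[4-(benzyloxy)phenyl]-4-[(tert-butyldiphenylsilyl)oxy]butanoic acid (C-2 epimers) | CC(C)(C)[Si](c1ccccc1)(c1ccccc1)OC[C@@H](c1cc(OCc2ccccc2)cc(OCc2ccccc2)c1)C(C(=O)O)c1ccc(OCc2ccccc2)cc1 | intermediate
15 | mixed trifluoroacetic anhydride (of acid 14; C-2 epimers) | CC(C)(C)[Si](c1ccccc1)(c1ccccc1)OC[C@@H](c1cc(OCc2ccccc2)cc(OCc2ccccc2)c1)C(C(=O)OC(=O)C(F)(F)F)c1ccc(OCc2ccccc2)cc1 | intermediate
16 | (2S,3R)-5,7-bis(benzyloxy)-2-[4-(benzyloxy)phenyl]-3-{[(tert-butyldiphenylsilyl)oxy]methyl}-2,3-dihydro-1H-inden-1-one (2,3-trans) | O=C1[C@H](c2ccc(OCc3ccccc3)cc2)[C@@H](CO[Si](c2ccccc2)(c2ccccc2)C(C)(C)C)c2cc(OCc3ccccc3)cc(OCc3ccccc3)c12 | intermediate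
17 | 1,3-bis(benzyloxy)-5-bromobenzene | Brc1cc(OCc2ccccc2)cc(OCc2ccccc2)c1 | starting material
18 | [3,5-bis(benzyloxy)phenyl]lithium | [Li]c1cc(OCc2ccccc2)cc(OCc2ccccc2)c1 | intermediate
19 | [3,5-bis(benzyloxy)phenyl]cerium dichloride | Cl[Ce](Cl)c1cc(OCc2ccccc2)cc(OCc2ccccc2)c1 | intermediate
20 | (2S,3R)-5,7-bis(benzyloxy)-1-[3,5-bis(benzyloxy)phenyl]-2-[4-(benzyloxy)phenyl]-3-{[(tert-butyldiphenylsilyl)oxy]methyl}-2,3-dihydro-1H-inden-1-ol (C-1 epimers) | OC1(c2cc(OCc3ccccc3)cc(OCc3ccccc3)c2)[C@H](c2ccc(OCc3ccccc3)cc2)[C@@H](CO[Si](c2ccccc2)(c2ccccc2)C(C)(C)C)c2cc(OCc3ccccc3)cc(OCc3ccccc3)c12 | intermediate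
21 | tert-butyl({(1S)-4,6-bis(benzyloxy)-3-[3,5-bis(benzyloxy)phenyl]-2-[4-(benzyloxy)phenyl]-1H-inden-1-yl}methoxy)diphenylsilane | CC(C)(C)[Si](c1ccccc1)(c1ccccc1)OC[C@@H]1C(c2ccc(OCc3ccccc3)cc2)=C(c2cc(OCc3ccccc3)cc(OCc3ccccc3)c2)c2c(OCc3ccccc3)cc(OCc3ccccc3)cc12 | intermediate
22 | (1R,2R,3R)-1-{[(tert-butyldiphenylsilyl)oxy]methyl}-3-(3,5-dihydroxyphenyl)-2-(4-hydroxyphenyl)-2,3-dihydro-1H-indene-4,6-diol (all-cis) | CC(C)(C)[Si](c1ccccc1)(c1ccccc1)OC[C@@H]1[C@H](c2ccc(O)cc2)[C@H](c2cc(O)cc(O)c2)c2c(O)cc(O)cc12 | intermediate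
23 | tert-butyl({(1R,2R,3R)-4,6-bis(benzyloxy)-3-[3,5-bis(benzyloxy)phenyl]-2-[4-(benzyloxy)phenyl]-2,3-dihydro-1H-inden-1-yl}methoxy)diphenylsilane | CC(C)(C)[Si](c1ccccc1)(c1ccccc1)OC[C@@H]1[C@H](c2ccc(OCc3ccccc3)cc2)[C@H](c2cc(OCc3ccccc3)cc(OCc3ccccc3)c2)c2c(OCc3ccccc3)cc(OCc3ccccc3)cc12 | intermediate
24 | {(1R,2R,3R)-4,6-bis(benzyloxy)-3-[3,5-bis(benzyloxy)phenyl]-2-[4-(benzyloxy)phenyl]-2,3-dihydro-1H-inden-1-yl}methanol | OC[C@@H]1[C@H](c2ccc(OCc3ccccc3)cc2)[C@H](c2cc(OCc3ccccc3)cc(OCc3ccccc3)c2)c2c(OCc3ccccc3)cc(OCc3ccccc3)cc12 | intermediate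
25 | (1R,2R,3R)-4,6-bis(benzyloxy)-3-[3,5-bis(benzyloxy)phenyl]-2-[4-(benzyloxy)phenyl]-2,3-dihydro-1H-indene-1-carbaldehyde | O=C[C@@H]1[C@H](c2ccc(OCc3ccccc3)cc2)[C@H](c2cc(OCc3ccccc3)cc(OCc3ccccc3)c2)c2c(OCc3ccccc3)cc(OCc3ccccc3)cc12 | intermediate
26 | 1-(benzyloxy)-4-bromobenzene | Brc1ccc(OCc2ccccc2)cc1 | starting material
27 | [4-(benzyloxy)phenyl]magnesium bromide | Br[Mg]c1ccc(OCc2ccccc2)cc1 | intermediate
28 | {(1R,2R,3R)-4,6-bis(benzyloxy)-3-[3,5-bis(benzyloxy)phenyl]-2-[4-(benzyloxy)phenyl]-2,3-dihydro-1H-inden-1-yl}[4-(benzyloxy)phenyl]methanol (carbinol epimers) | OC(c1ccc(OCc2ccccc2)cc1)[C@@H]1[C@H](c2ccc(OCc3ccccc3)cc2)[C@H](c2cc(OCc3ccccc3)cc(OCc3ccccc3)c2)c2c(OCc3ccccc3)cc(OCc3ccccc3)cc12 | intermediate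
29 | {(1R,2R,3R)-4,6-bis(benzyloxy)-3-[3,5-bis(benzyloxy)phenyl]-2-[4-(benzyloxy)phenyl]-2,3-dihydro-1H-inden-1-yl}[4-(benzyloxy)phenyl]methanone | O=C(c1ccc(OCc2ccccc2)cc1)[C@@H]1[C@H](c2ccc(OCc3ccccc3)cc2)[C@H](c2cc(OCc3ccccc3)cc(OCc3ccccc3)c2)c2c(OCc3ccccc3)cc(OCc3ccccc3)cc12 | intermediate
30 | [(1R,2R,3R)-3-(3,5-dihydroxyphenyl)-4,6-dihydroxy-2-(4-hydroxyphenyl)-2,3-dihydro-1H-inden-1-yl](4-hydroxyphenyl)methanone | O=C(c1ccc(O)cc1)[C@H]1c2cc(O)cc(O)c2[C@@H](c2cc(O)cc(O)c2)[C@H]1c1ccc(O)cc1 | target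

**Step count and risks**

Total steps: 18. Longest linear sequence: 17 (steps 1–3 and 5–18, from 1; step 4 is the side branch).

The three steps most likely to fail:

Step 5. The titanium enolate of the hindered α-aryl imide may add sluggishly to 9, or TiCl4 may degrade the nitronate. The fallback makes the same C–C bond by enamine catalysis and sets out from acid 3. BH3·THF reduces 3 to 2-[3,5-bis(benzyloxy)phenyl]ethanol F1, and Dess–Martin oxidation gives 2-[3,5-bis(benzyloxy)phenyl]acetaldehyde F2, used at once. F2 adds to nitrostyrene 9 under (R)-α,α-diphenylprolinol trimethylsilyl ether catalysis (10 mol %, toluene, 0 °C). The catalyst shields one face of the E-enamine, so the α-centre is again R, and the product is (2R)-2-[3,5-bis(benzyloxy)phenyl]-3-[4-(benzyloxy)phenyl]-4-nitrobutanal F3. NaBH4/MeOH is added to the same flask before the α-aryl aldehyde can epimerise, and the route is rejoined at nitro alcohol 12.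

Step 10. The 2-aryl-indanone 16 is hindered and very easily enolised, so the arylcerium reagent may only return starting ketone. The fallback uses that enolisation and sets out from 16. KHMDS (exactly 1.0 equiv, −78 °C) and N-(5-chloropyridin-2-yl)triflimide give (1S)-4,6-bis(benzyloxy)-2-[4-(benzyloxy)phenyl]-1-{[(tert-butyldiphenylsilyl)oxy]methyl}-1H-inden-3-yl trifluoromethanesulfonate F4. Bromide 17 is converted through 18 and ZnCl2 into [3,5-bis(benzyloxy)phenyl]zinc chloride F5. A base-free Negishi coupling of F4 with F5 (Pd(PPh3)4, LiCl, THF, 40 °C) gives indene 21 directly, so alcohol 20 and step 11 are bypassed and the route is rejoined at 21.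

Step 16. The all-cis aldehyde 25 is the less stable C-1 epimer and is α-aryl, so the basic Grignard reagent may enolise it and erode C-1; the same centre stays enolisable in 29. The fallback resets C-1 instead of protecting it. It sets out from ketone 29 as obtained, contaminated by its C-1 epimer {(1S,2R,3R)-4,6-bis(benzyloxy)-3-[3,5-bis(benzyloxy)phenyl]-2-[4-(benzyloxy)phenyl]-2,3-dihydro-1H-inden-1-yl}[4-(benzyloxy)phenyl]methanone F6. LiHMDS (THF, −78 °C) converts both into the same lithium enolate of 29 F7 (C-1 sp2, C-2 and C-3 untouched). Kinetic protonation with acetic acid at −78 °C delivers the proton to the face of C-1 opposite the cis C-2 and C-3 aryl groups (Zimmerman-type kinetic ketonisation, which gives the less stable cis isomer), and the route is rejoined at all-cis 29.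

**Further compounds**
F1 | step 5 | 2-[3,5-bis(benzyloxy)phenyl]ethanol | OCCc1cc(OCc2ccccc2)cc(OCc2ccccc2)c1
F2 | step 5 | 2-[3,5-bis(benzyloxy)phenyl]acetaldehyde | O=CCc1cc(OCc2ccccc2)cc(OCc2ccccc2)c1
F3 | step 5 | (2R)-2-[3,5-bis(benzyloxy)phenyl]-3-[4-(benzyloxy)phenyl]-4-nitrobutanal (C-3 epimers, syn major) | O=C[C@@H](c1cc(OCc2ccccc2)cc(OCc2ccccc2)c1)C(C[N+](=O)[O-])c1ccc(OCc2ccccc2)cc1
F4 | step 10 | (1S)-4,6-bis(benzyloxy)-2-[4-(benzyloxy)phenyl]-1-{[(tert-butyldiphenylsilyl)oxy]methyl}-1H-inden-3-yl trifluoromethanesulfonate | CC(C)(C)[Si](c1ccccc1)(c1ccccc1)OC[C@@H]1C(c2ccc(OCc3ccccc3)cc2)=C(OS(=O)(=O)C(F)(F)F)c2c(OCc3ccccc3)cc(OCc3ccccc3)cc12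
F5 | step 10 | [3,5-bis(benzyloxy)phenyl]zinc chloride | Cl[Zn]c1cc(OCc2ccccc2)cc(OCc2ccccc2)c1
F6 | step 16 | {(1S,2R,3R)-4,6-bis(benzyloxy)-3-[3,5-bis(benzyloxy)phenyl]-2-[4-(benzyloxy)phenyl]-2,3-dihydro-1H-inden-1-yl}[4-(benzyloxy)phenyl]methanone (C-1 epimer of 29) | O=C(c1ccc(OCc2ccccc2)cc1)[C@H]1[C@H](c2ccc(OCc3ccccc3)cc2)[C@H](c2cc(OCc3ccccc3)cc(OCc3ccccc3)c2)c2c(OCc3ccccc3)cc(OCc3ccccc3)cc12
F7 | step 16 | lithium enolate of 29 (C-1 sp2; C-2 and C-3 as in 29) | [Li]OC(c1ccc(OCc2ccccc2)cc1)=C1[C@H](c2ccc(OCc3ccccc3)cc2)[C@H](c2cc(OCc3ccccc3)cc(OCc3ccccc3)c2)c2c(OCc3ccccc3)cc(OCc3ccccc3)cc12
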